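**Strategy.** The dihydrofuran ring is closed last at O1–C2. Ring B of the flavone is a hydroquinone (O4 and O7 of the benzofuran are para), so it is carried as a 2-hydroxy-1,4-benzoquinone: O1 is then the acidic enol oxygen and C3a the nucleophilic carbon of a cyclic 1,3-dicarbonyl. Its C3a-benzylidene derivative (a quinone methide, released from a sulfone) takes up a chiral benzylic sulfonium ylide in a formal [4+1] annulation: conjugate addition forms C2–C3, then O1 displaces the sulfide at C2. One operation joins the flavone, 4-oxyphenyl and 3,5-dioxyphenyl units and sets both stereocenters; hydrogenation then reduces the quinone and removes all benzyl groups.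

Key step: step 12

Remark: 2,4,5-trimethoxybenzoyl chloride and the cyclic sulfate of (2R,5R)-hexane-2,5-diol (either enantiomer) are taken as catalogue compounds.
Remark: the facial preference of the thiolane ylide is taken from its benzylidene transfer to aldehydes ((2R,5R)-sulfide giving (S,S)-epoxides); if the annulation ran with the opposite sense, the enantiomeric sulfide would be used.

**Step 1**
Reactants: 1 3,5-bis(benzyloxy)phenol
Product: 2 2,6-bis(benzyloxy)-4-hydroxybenzaldehyde
Conditions: POCl3, DMF, 0 °C to rt; then H2O, 50 °C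
Reagents that add atoms: N,N-dimethylformamide CN(C)C=O; water O
Why: Vilsmeier–Haack formylation of the phloroglucinol-type ring should go mainly para to the free hydroxyl (between the two benzyloxy groups), as with 3,5-dialkoxyphenols, and the chelated ortho isomer is removed by chromatography.

**Step 2**
Reactants: 2 2,6-bis(benzyloxy)-4-hydroxybenzaldehyde
Product: 3 3,5-bis(benzyloxy)-4-methylphenol
Conditions: Et3SiH (3 equiv), CF3CO2H, CH2Cl2, 0 °C
Reagents that add atoms: none
Why: Ionic hydrogenation of the aldehyde, which is flanked by three donor oxygens and reduces through its stabilised benzylic cation to the methyl group, should spare the benzyl ethers in cold acid and gives a symmetric phenol whose two ortho positions are equivalent.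

**Step 3**
Reactants: 3 3,5-bis(benzyloxy)-4-methylphenol
Product: 4 3,5-bis(benzyloxy)-2-bromo-4-methylphenol
Conditions: NBS (1.0 equiv), CH2Cl2, −78 to −40 °C
Reagents that add atoms: N-bromosuccinimide O=C1CCC(=O)N1Br
Why: Electrophilic bromination ortho to the free phenol can only hit two equivalent positions, so one equivalent at low temperature should give the monobromide.

**Step 4**
Reactants: 4 3,5-bis(benzyloxy)-2-bromo-4-methylphenol; 5 N,2-dimethoxy-N-methylacetamide
Product: 6 1-[2,4-bis(benzyloxy)-6-hydroxy-3-methylphenyl]-2-methoxyethan-1-one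
Conditions: n-BuLi (2.1 equiv), THF, −78 °C; then 5, −78 to 0 °C; then 1 M HCl
Reagents that add atoms: none
Why: Bromine–lithium exchange on the lithium phenoxide followed by Weinreb ketone synthesis places the methoxyacetyl group between the free hydroxyl and a benzyloxy group without Lewis acid, which fixes the 6-methyl (not 8-methyl) chromone regiochemistry.

**Step 5**
Reactants: 6 1-[2,4-bis(benzyloxy)-6-hydroxy-3-methylphenyl]-2-methoxyethan-1-one; 7 2,4,5-trimethoxybenzoyl chloride
Product: 8 1-[2,4-bis(benzyloxy)-6-hydroxy-3-methylphenyl]-2-methoxy-3-(2,4,5-trimethoxyphenyl)propane-1,3-dione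
Conditions: LiN(SiMe3)2 (3.2 equiv), THF, −78 °C; then 7, −78 °C to rt; then 1 M HCl
Reagents that add atoms: none
Why: One-pot Baker–Venkataraman-type Claisen acylation of the phenoxide–enolate dianion should give the 2-methoxy-1,3-diketone, whose enolisable C2 centre disappears in the next step.

**Step 6**
Reactants: 8 the 2-methoxy-1,3-diketone
Product: 9 5,7-bis(benzyloxy)-3-methoxy-6-methyl-2-(2,4,5-trimethoxyphenyl)-4H-chromen-4-one
Conditions: AcOH, H2SO4 (cat.), 50 °C
Reagents that add atoms: none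
Why: Acid-catalysed cyclodehydration (flavone synthesis) can give only one chromone because the ring A hydroxyl next to the ring hydrogen is the only free phenol, and benzyl ethers tolerate warm acetic acid.

**Step 7**
Reactants: 9 the 2',4',5'-trimethoxyflavone
Product: 10 2-[5,7-bis(benzyloxy)-3-methoxy-6-methyl-4-oxo-4H-chromen-2-yl]-5-methoxy-1,4-benzoquinone
Conditions: (NH4)2Ce(NO3)6 (2.5 equiv), MeCN/H2O, 0 °C
Reagents that add atoms: water O
Why: Oxidative demethylation of the para-dimethoxy pair (2'- and 5'-OMe) of the 1,2,4-trimethoxyarene should give the 2-methoxy-1,4-benzoquinone, while the carbonyl-deactivated ring A, its benzyl ethers and the 3-OMe enol ether are poorer electron donors and should survive.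

**Step 8**
Reactants: 10 the methoxyquinone
Product: 11 2-[5,7-bis(benzyloxy)-3-methoxy-6-methyl-4-oxo-4H-chromen-2-yl]-5-hydroxy-1,4-benzoquinone
Conditions: 1 M NaOH, THF, 0 °C, short time; then 1 M HCl
Reagents that add atoms: sodium hydroxide [Na+].[OH-]
Why: Addition–elimination of hydroxide at the vinylogous ester carbon (saponification of the methoxyquinone) liberates the vinylogous acid, and cold dilute base should leave the flavone and benzyl ethers intact.

**Step 9**
Reactants: 11 the hydroxyquinone; 12 4-(benzyloxy)benzaldehyde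
Product: 13 3-{[4-(benzyloxy)phenyl](4-methylbenzenesulfonyl)methyl}-5-[5,7-bis(benzyloxy)-3-methoxy-6-methyl-4-oxo-4H-chromen-2-yl]-2-hydroxy-1,4-benzoquinone (racemic)
Conditions: p-TolSO2Na, HCO2H, THF/H2O, rt
Reagents that add atoms: sodium p-toluenesulfinate Cc1ccc(S(=O)[O-])cc1.[Na+]
Why: In a three-component Knoevenagel/sulfa-Michael reaction the only enol carbon of the hydroxyquinone (C3, between C2–OH and C4=O) condenses with the aldehyde and the sulfinic acid traps the methide, which should give a storable sulfone that returns the methide with base.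

**Step 10**
Reactants: 14 (4R,7R)-4,7-dimethyl-1,3,2-dioxathiepane 2,2-dioxide
Product: 15 (2S,5S)-2,5-dimethylthiolane
Conditions: Na2S·9H2O, DMSO, rt to 70 °C
Reagents that add atoms: sodium sulfide [Na+].[Na+].[S-2]
Why: Double SN2 displacement (opening of the cyclic sulfate, then 5-exo-tet closure on the sulfate monoester) inverts both carbinol centres, so the (4R,7R)-sulfate should give the (2S,5S)-thiolane.

**Step 11**
Reactants: 15 (2S,5S)-2,5-dimethylthiolane; 16 3,5-bis(benzyloxy)benzyl bromide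
Product: 17 (2S,5S)-1-[3,5-bis(benzyloxy)benzyl]-2,5-dimethylthiolan-1-ium trifluoromethanesulfonate
Conditions: AgOSO2CF3, CH2Cl2, 0 °C to rt, dark
Reagents that add atoms: silver trifluoromethanesulfonate [Ag+].[O-]S(=O)(=O)C(F)(F)F
Why: S-Alkylation is driven by precipitation of AgBr, and the C2-symmetric sulfide gives a single salt because its sulfur is not stereogenic.

**Step 12**
Reactants: 13 the sulfone; 17 the chiral sulfonium triflate
Product: 21 (2S,3S)-2-[3,5-bis(benzyloxy)phenyl]-3-[4-(benzyloxy)phenyl]-5-[5,7-bis(benzyloxy)-3-methoxy-6-methyl-4-oxo-4H-chromen-2-yl]-2,3-dihydro-1-benzofuran-4,7-dione, via sulfonium ylide 18 (not isolated), via quinone methide 19 (not isolated), via betaine 20 (not isolated)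
Conditions: Cs2CO3 (3 equiv), 17 (1.1 equiv), MeCN, −20 °C to rt
Reagents that add atoms: none
Why: Carbonate deprotonates the hydroxyquinone of 13, which expels sulfinate to give methide 19, and deprotonates 17 to ylide 18; 18 adds to the exocyclic carbon of 19 (forming C2–C3 and betaine 20) and the enolate oxygen then displaces the thiolane at the benzylic carbon (forming O1–C2). The closest known reaction type is the formal [4+1] annulation of sulfonium ylides with ortho-quinone methides or alkylidene 1,3-dicarbonyls to trans-2,3-dihydro(benzo)furans. The dihydrofuran closes by a 5-exo-tet SN2 O-alkylation with inversion at C2. C2 is controlled by the (2S,5S)-thiolane, whose methyl group cis to the ylide shields one face of the ylide carbon, which after inversion corresponds to 2S; C3 follows from the anti addition and closure that place the two aryl groups trans, also the more stable arrangement. The step needs closure through the oxygen on C2 of the quinone (giving the para-quinone) and not through the C4 carbonyl oxygen (ortho-quinone), which the higher charge density on the 2-oxido oxygen and the chromone flanking the C4 oxygen should secure. Attack of the ylide on the ring is disfavoured because the quinone stays anionic until the methide forms, and the methide is by far the best acceptor present.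

**Step 13**
Reactants: 21 the dihydrofuranoquinone
Product: 22 2-[(2S,3S)-2-(3,5-dihydroxyphenyl)-4,7-dihydroxy-3-(4-hydroxyphenyl)-2,3-dihydro-1-benzofuran-5-yl]-5,7-dihydroxy-3-methoxy-6-methyl-4H-chromen-4-one
Conditions: H2 (1 atm), Pd/C (10 wt% Pd), EtOAc/MeOH, rt, used without delay; isolation under argon
Reagents that add atoms: none
Why: Catalytic hydrogenation should reduce the quinone to the hydroquinone and hydrogenolyse the five benzyl ethers, while the tetrasubstituted chromone double bond, the 3-OMe group and the dihydrofuran C2–O bond (its aryl group carries only meta oxygens) should survive at 1 atm and no stereocenter is touched.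

**Compound list**
1 | 3,5-bis(benzyloxy)phenol | Oc1cc(OCc2ccccc2)cc(OCc2ccccc2)c1 | starting material
2 | 2,6-bis(benzyloxy)-4-hydroxybenzaldehyde | O=Cc1c(OCc2ccccc2)cc(O)cc1OCc1ccccc1 | intermediate
3 | 3,5-bis(benzyloxy)-4-methylphenol | Cc1c(OCc2ccccc2)cc(O)cc1OCc1ccccc1 | intermediate
4 | 3,5-bis(benzyloxy)-2-bromo-4-methylphenol | Cc1c(OCc2ccccc2)cc(O)c(Br)c1OCc1ccccc1 | intermediate
5 | N,2-dimethoxy-N-methylacetamide | COCC(=O)N(C)OC | starting material
6 | 1-[2,4-bis(benzyloxy)-6-hydroxy-3-methylphenyl]-2-methoxyethan-1-one | COCC(=O)c1c(O)cc(OCc2ccccc2)c(C)c1OCc1ccccc1 | intermediate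
7 | 2,4,5-trimethoxybenzoyl chloride | COc1cc(OC)c(OC)cc1C(=O)Cl | starting material
8 | 1-[2,4-bis(benzyloxy)-6-hydroxy-3-methylphenyl]-2-methoxy-3-(2,4,5-trimethoxyphenyl)propane-1,3-dione (racemic, enolisable) | COC(C(=O)c1c(O)cc(OCc2ccccc2)c(C)c1OCc1ccccc1)C(=O)c1cc(OC)c(OC)cc1OC | intermediate
9 | 5,7-bis(benzyloxy)-3-methoxy-6-methyl-2-(2,4,5-trimethoxyphenyl)-4H-chromen-4-one | COc1c(-c2cc(OC)c(OC)cc2OC)oc2cc(OCc3ccccc3)c(C)c(OCc3ccccc3)c2c1=O | intermediate
10 | 2-[5,7-bis(benzyloxy)-3-methoxy-6-methyl-4-oxo-4H-chromen-2-yl]-5-methoxy-1,4-benzoquinone | COc1c(C2=CC(=O)C(OC)=CC2=O)oc2cc(OCc3ccccc3)c(C)c(OCc3ccccc3)c2c1=O | intermediate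
11 | 2-[5,7-bis(benzyloxy)-3-methoxy-6-methyl-4-oxo-4H-chromen-2-yl]-5-hydroxy-1,4-benzoquinone | COc1c(C2=CC(=O)C(O)=CC2=O)oc2cc(OCc3ccccc3)c(C)c(OCc3ccccc3)c2c1=O | intermediate
12 | 4-(benzyloxy)benzaldehyde | O=Cc1ccc(OCc2ccccc2)cc1 | starting material
13 | 3-{[4-(benzyloxy)phenyl](4-methylbenzenesulfonyl)methyl}-5-[5,7-bis(benzyloxy)-3-methoxy-6-methyl-4-oxo-4H-chromen-2-yl]-2-hydroxy-1,4-benzoquinone (racemic) | COc1c(C2=CC(=O)C(O)=C(C(c3ccc(OCc4ccccc4)cc3)S(=O)(=O)c3ccc(C)cc3)C2=O)oc2cc(OCc3ccccc3)c(C)c(OCc3ccccc3)c2c1=O | intermediate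
14 | (4R,7R)-4,7-dimethyl-1,3,2-dioxathiepane 2,2-dioxide | C[C@@H]1CC[C@@H](C)OS(=O)(=O)O1 | starting material
15 | (2S,5S)-2,5-dimethylthiolane | C[C@H]1CC[C@H](C)S1 | intermediate
16 | 3,5-bis(benzyloxy)benzyl bromide | BrCc1cc(OCc2ccccc2)cc(OCc2ccccc2)c1 | starting material
17 | (2S,5S)-1-[3,5-bis(benzyloxy)benzyl]-2,5-dimethylthiolan-1-ium trifluoromethanesulfonate | C[C@H]1CC[C@H](C)[S+]1Cc1cc(OCc2ccccc2)cc(OCc2ccccc2)c1.[O-]S(=O)(=O)C(F)(F)F | intermediate
18 | sulfonium ylide of 17 (not isolated) | C[C@H]1CC[C@H](C)[S+]1[CH-]c1cc(OCc2ccccc2)cc(OCc2ccccc2)c1 | intermediate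
19 | quinone methide, 3-[4-(benzyloxy)benzylidene]-5-(chromen-2-yl)cyclohex-5-ene-1,2,4-trione (alkene geometry not fixed, not isolated) | COc1c(C2=CC(=O)C(=O)C(=Cc3ccc(OCc4ccccc4)cc3)C2=O)oc2cc(OCc3ccccc3)c(C)c(OCc3ccccc3)c2c1=O | intermediate
20 | betaine, oxido-quinone carrying the 1,2-diaryl-2-sulfonioethyl chain at C3 (not isolated) | COc1c(C2=CC(=O)C([O-])=C(C2=O)[C@H](c2ccc(OCc3ccccc3)cc2)[C@H](c2cc(OCc3ccccc3)cc(OCc3ccccc3)c2)[S+]2[C@@H](C)CC[C@@H]2C)oc2cc(OCc3ccccc3)c(C)c(OCc3ccccc3)c2c1=O | intermediate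
21 | (2S,3S)-2-[3,5-bis(benzyloxy)phenyl]-3-[4-(benzyloxy)phenyl]-5-[5,7-bis(benzyloxy)-3-methoxy-6-methyl-4-oxo-4H-chromen-2-yl]-2,3-dihydro-1-benzofuran-4,7-dione | COc1c(C2=CC(=O)C3=C(C2=O)[C@H](c2ccc(OCc4ccccc4)cc2)[C@@H](c2cc(OCc4ccccc4)cc(OCc4ccccc4)c2)O3)oc2cc(OCc3ccccc3)c(C)c(OCc3ccccc3)c2c1=O | intermediate
22 | 2-[(2S,3S)-2-(3,5-dihydroxyphenyl)-4,7-dihydroxy-3-(4-hydroxyphenyl)-2,3-dihydro-1-benzofuran-5-yl]-5,7-dihydroxy-3-methoxy-6-methyl-4H-chromen-4-one | COc1c(-c2cc(O)c3c(c2O)[C@H](c2ccc(O)cc2)[C@@H](c2cc(O)cc(O)c2)O3)oc2cc(O)c(C)c(O)c2c1=O | target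

**Step count.** Total: 13 steps. Longest linear sequence: 11 steps (steps 1–9, 12, 13); steps 10 and 11 make the sulfonium salt.

**Steps most likely to fail**

Step 12. The ambident oxido-quinone may close through the C4 oxygen and give the angular ortho-quinone. The ylide may also be consumed by addition to the ring of the product quinone, and prolonged base may isomerise 21 by loss of the C3 proton (γ to the C7 carbonyl). Facial control may be incomplete. Fallback, from 11 and 12, back at 21: the C2 unit is delivered as an enantiopure epoxide and the ether bond is closed in a separate step. (2R,5R)-2,5-dimethylthiolane F1, made like 15 from the enantiomeric cyclic sulfate, is alkylated in situ by 16 to (2R,5R)-1-[3,5-bis(benzyloxy)benzyl]-2,5-dimethylthiolan-1-ium bromide F2. The ylide of F2 (NaOH, t-BuOH/H2O, rt) should convert 12 into (2S,3S)-2-[4-(benzyloxy)phenyl]-3-[3,5-bis(benzyloxy)phenyl]oxirane F3 by asymmetric sulfur-ylide epoxidation. The enol carbon C3 of 11 then opens F3 at the carbon bearing the 4-(benzyloxy)phenyl group with inversion ((CF3)2CHOH, 0 °C, Friedel–Crafts-type epoxide opening). This should give 3-{(1S,2R)-1-[4-(benzyloxy)phenyl]-2-[3,5-bis(benzyloxy)phenyl]-2-hydroxyethyl}-5-[5,7-bis(benzyloxy)-3-methoxy-6-methyl-4-oxo-4H-chromen-2-yl]-2-hydroxy-1,4-benzoquinone F4. Mitsunobu cyclisation (PPh3, DIAD, THF, 0 °C) forms O1–C2 with inversion and gives 21.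

Step 9. The sulfinic acid may add to the quinone ring at C6, or the methide may be captured by a second molecule of 11 instead of sulfinate. Fallback, from 11, back at 21 through 19: 11, 12 and pyrrolidine (EtOH, rt) should give the zwitterionic Mannich base 3-{[4-(benzyloxy)phenyl](pyrrolidin-1-yl)methyl}-5-[5,7-bis(benzyloxy)-3-methoxy-6-methyl-4-oxo-4H-chromen-2-yl]-2-hydroxy-1,4-benzoquinone F5. This is a Betti-type aminoalkylation, routine for 2-hydroxy-1,4-naphthoquinone, and no sulfur nucleophile is present. F5 takes the place of 13 in step 12 (17, Cs2CO3, MeCN, 40 °C), where loss of pyrrolidine releases 19 and the annulation gives 21.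

Step 7. Oxidation may be unselective (benzylic oxidation of the benzyl ethers, attack on ring A), or the 4',5'-dimethoxy pair may be cleaved to an ortho-quinone. Fallback, from 9, back at 10: potential-controlled anodic oxidation of 9 (Pt anode, LiClO4, MeOH, 0 °C, undivided cell) should give the quinone bis(dimethyl ketal) 5,7-bis(benzyloxy)-3-methoxy-6-methyl-2-(3,3,4,6,6-pentamethoxycyclohexa-1,4-dien-1-yl)-4H-chromen-4-one F6. Hydrolysis of both ketals (AcOH/H2O, rt) then gives 10.

**Further compounds**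
F1 | step 12 | (2R,5R)-2,5-dimethylthiolane | C[C@@H]1CC[C@@H](C)S1
F2 | step 12 | (2R,5R)-1-[3,5-bis(benzyloxy)benzyl]-2,5-dimethylthiolan-1-ium bromide | C[C@@H]1CC[C@@H](C)[S+]1Cc1cc(OCc2ccccc2)cc(OCc2ccccc2)c1.[Br-]
F3 | step 12 | (2S,3S)-2-[4-(benzyloxy)phenyl]-3-[3,5-bis(benzyloxy)phenyl]oxirane | c1ccc(COc2ccc([C@@H]3O[C@H]3c3cc(OCc4ccccc4)cc(OCc4ccccc4)c3)cc2)cc1
F4 | step 12 | 3-{(1S,2R)-1-[4-(benzyloxy)phenyl]-2-[3,5-bis(benzyloxy)phenyl]-2-hydroxyethyl}-5-[5,7-bis(benzyloxy)-3-methoxy-6-methyl-4-oxo-4H-chromen-2-yl]-2-hydroxy-1,4-benzoquinone | COc1c(C2=CC(=O)C(O)=C(C2=O)[C@H](c2ccc(OCc3ccccc3)cc2)[C@@H](O)c2cc(OCc3ccccc3)cc(OCc3ccccc3)c2)oc2cc(OCc3ccccc3)c(C)c(OCc3ccccc3)c2c1=O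
F5 | step 9 | 3-{[4-(benzyloxy)phenyl](pyrrolidin-1-yl)methyl}-5-[5,7-bis(benzyloxy)-3-methoxy-6-methyl-4-oxo-4H-chromen-2-yl]-2-hydroxy-1,4-benzoquinone (racemic) | COc1c(C2=CC(=O)C(O)=C(C(c3ccc(OCc4ccccc4)cc3)N3CCCC3)C2=O)oc2cc(OCc3ccccc3)c(C)c(OCc3ccccc3)c2c1=O
F6 | step 7 | 5,7-bis(benzyloxy)-3-methoxy-6-methyl-2-(3,3,4,6,6-pentamethoxycyclohexa-1,4-dien-1-yl)-4H-chromen-4-one | COc1c(C2=CC(OC)(OC)C(OC)=CC2(OC)OC)oc2cc(OCc3ccccc3)c(C)c(OCc3ccccc3)c2c1=O
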